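# Proposed synthesis of (-)-(7R,8S,7'E)-3,4,5,5'-tetramethoxy-4',7-epoxy-8,3'-neolign-7'-ene-9,9'-diol (16)

Ring A is the 3,4,5-trimethoxyphenyl ring (C1 to C6) and ring B is the benzo ring of the dihydrobenzofuran (C1' to C6'). Compound numbers are those of the steps and of the compound list.

## Analysis of the target

Target 16 is a 2-aryl-3-(hydroxymethyl)-2,3-dihydrobenzofuran. The five-membered ring O-C7-C8-C3'-C4' is fused to ring B, C7 carries ring A and C8 carries the C9 hydroxymethyl group. Ring B is 1,3,4,5-tetrasubstituted, with the (E)-3-hydroxyprop-1-enyl chain at C1' and a methoxy group at C5' next to the ring oxygen on C4'. The two stereocentres are contiguous, C7 (R) and C8 (S), and the aryl and hydroxymethyl groups are trans on the ring. C7 is a benzylic ether carbon that can ionise under acid, the cinnamyl alcohol is sensitive to acid and to oxidants, and both arenes are electron-rich. The difficulty lies in fixing the absolute configuration at C7, in obtaining the trans relation at C8 (a centre that cannot be equilibrated once C9 is an alcohol), and in forming the C8-C3' bond at a crowded ring position while the two primary alcohols stay distinguishable. The strategy rests on the surroundings of C8: it is bonded to C3' and to the oxygen-bearing C9, and C3' is ortho to the C4'-O-C7 linkage. An aryl radical at C3' therefore lies five atoms from a C8=C9 vinyl group on C7, so 5-exo closure makes C8-C3' and the dihydrofuran ring and leaves a radical at C9, exactly where oxygen is needed.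

## Retrosynthetic reasoning

**Side chain (16 to 13).** The C9' alcohol of 16 is taken back to the ester of cinnamate 15. The C7'=C8' double bond is then cut in a Wittig sense to aldehyde 14, which is generated in the flask from diol 13 by oxidation of the benzylic alcohol only. The cut is placed here because the cinnamyl alcohol is the most fragile group of the target and should appear last. It also lets ring B carry a robust ester, not an alkene, through the radical step. The forward reactions have to tell the benzylic C7' alcohol from the saturated C9 alcohol and give the E alkene.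

**Unmasking (13 to 11).** Diol 13 comes from hydroxy ester 12 by reduction of the aryl ester, and 12 from alkoxyamine 11 by cleavage of the N-O bond. The aminoxyl group on C9 is a masked hydroxyl. It is removed directly after the key step, while the molecule still lacks the acid-sensitive cinnamyl alcohol.

**Key disconnection (11 to 7 and 8).** In 11 the bonds C8-C3' and C9-O are cut together, which leads back to aryl iodide 7 and the nitroxyl radical 8. These two bonds sit at the two ends of a vinyl group that hangs on C7, so one operation closes the ring, makes a C-C and a C-O bond and creates the C8 stereocentre under the influence of C7. A cut at C7-C8 or at O-C7 would instead require both stereocentres to be made at once. The forward reaction has to generate the radical at C3' only, close 5-exo before the radical is quenched, capture C9 by oxygen and not by hydrogen, and deliver the trans ring.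

**Ether bond (7 to 6 and 5).** The O-C7 bond of 7 is cut, not the C4'-O bond, which gives aryloxide 6 and cinnamyl carbonate 5. Both pieces are achiral, and the C7 stereocentre then arises in the bond-forming step itself, a branched-selective, enantioselective iridium-catalysed allylic etherification. Cutting C4'-O would call for a preformed chiral secondary alcohol and a substitution on a hindered, weakly activated arene. The forward reaction has to favour the branched over the linear ether and control the face of attack.

**Fragments.** Carbonate 5 comes from allylic alcohol 4, and 4 from the commercial cinnamate 3 by 1,2-reduction. Aryloxide 6 is the lithium salt of iodophenol 2, which comes from methyl vanillate 1 by iodination ortho to the hydroxyl group.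

## Alternatives that were turned down

**Alternative 1: three-component conjunctive coupling.**
- Disconnection: C8-C3' and C7-C1 are both cut. This leaves the alkenyl boronate A2 (C7 to C9 with a silyl-protected C9 oxygen), ring A as aryllithium A3 and ring B as aryl triflate A5. The O-C4' bond is closed later.
- Forward key step: A2 and A3 form the boron ate complex A4. With A5, Pd(OAc)2 and the chiral ferrocenyl bisphosphine MandyPhos, a divalent arylpalladium species activates the alkene, ring A shifts from boron to C7 anti to the metal, and reductive elimination places ring B on C8. The product is A1.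
- For: the step is convergent, and both stereocentres come from one catalyst-controlled, stereospecific addition across an E alkene. On this point it is stronger than the chosen route, where C8 depends on induction from C7.
- Against: a 1,2-disubstituted alkenyl boronate binds palladium less readily than a vinyl boronate and tends to undergo direct Suzuki coupling instead, and a pinacol ester is the least favourable boron ligand in that respect. A5 carries an ortho fluorine and an ester that must never meet free A3. After the key step the route still needs oxidation of the C-B bond, ring closure by displacement of a fluoride that is activated only by a para ester, desilylation and the whole side-chain elaboration.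
- Comparison: the sequence is longer and its central step is less secure. The chosen route offers a key step that closes the ring and installs the C9 oxygen in the same operation, through elementary radical steps whose relative rates are well understood.

**Alternative 2: [4+1] annulation of an o-quinone methide with a chiral sulfur ylide.**
- Disconnection: C7-C8 and O-C7 are cut. Ring B with C8 and C9 comes as sulfone A7, and ring A with C7 as sulfonium salt A8 (drawn with one enantiomer of a C2-symmetric thiolane; the enantiomer that leads to 7R would be used).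
- Forward key step: base eliminates sulfinate from A7 to give the o-quinone methide A9 and deprotonates A8 to the ylide A10. The ylide carbon adds to the exocyclic C8, and the phenoxide displaces the sulfide at C7 to give A6.
- For: the ring, the C7-C8 bond and both stereocentres form in one mild step, and the trans ring follows from the substitution mechanism. The aryl bromide allows the C7' to C9' chain to be attached by a Heck reaction, so the endgame is shorter than in the chosen route.
- Against: A9 carries an alkyl group with hydrogens on C9 and can tautomerise to a vinyl phenol before the ylide arrives, and this reaction type is established mainly for aryl-substituted quinone methides. The absolute configuration of both centres depends on the facial selectivity of a stoichiometric, semi-stabilised benzylic ylide toward a planar partner.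
- Comparison: the alternative loads lifetime of the intermediate, diastereocontrol and enantiocontrol onto a single step. The chosen route separates them: C7 is set by a catalytic allylic substitution and the ring is closed in a separate, fast radical step.

**Alternative 3: ring contraction of a flavanone by oxidative 1,2-aryl shift.**
- Disconnection: the C8-C3' bond is traced back to the C9-C3' bond of flavanone A12, in which C9 is the ketone carbon.
- Forward key step: with PhI(OAc)2, HC(OMe)3 and H2SO4 in methanol the enol ether of A12 is attacked at C8 by the iodane. Ring B carbon C3' then shifts from C9 to C8 as the iodane leaves, the pyranone contracts, and C9 emerges as the methyl ester of A11.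
- For: the reaction type is established for flavanones, A12 is two steps from simple aromatic building blocks, and C9 arrives at a useful oxidation level. The trans ester is the thermodynamically preferred one and can be corrected by base, so on step count and on relative configuration this alternative is at least as good as the chosen route.
- Against: the absolute configuration depends entirely on an enantiopure flavanone. Its C7 centre is set with difficulty and is labile, because the six-membered ring can open and re-close by a retro-oxa-Michael path under the strongly acidic conditions of the key step. The electron-rich ring A can also migrate from C7 to C8, and dehydrogenation across C7-C8 competes.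
- Comparison: the chosen route sets C7 by catalytic asymmetric C-O bond formation and then keeps it in a five-membered ring that cannot open by a comparable pathway.

Key step: step 5

## Remarks before the steps

Remark on step 4: L is O,O'-[(R)-1,1'-binaphthyl-2,2'-diyl] N,N-bis[(R)-1-phenylethyl]phosphoramidite. It is assumed to give the (R)-ether by attack of the aryloxide on the face of the allyl ligand away from the metal, as with other heteroatom nucleophiles on cinnamyl carbonates; if the sense of induction is the opposite, the enantiomeric ligand is used with no other change.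

Remark on materials: ester 3 is taken as a catalogue compound.

## Steps

Step 1
Reactants: 1 methyl vanillate (methyl 4-hydroxy-3-methoxybenzoate)
Product: 2 methyl 4-hydroxy-3-iodo-5-methoxybenzoate
Conditions: NIS (1.05 equiv), CF3CO2H (cat.), MeCN, rt
Reagents that add atoms: N-iodosuccinimide, O=C1CCC(=O)N1I
Why: Electrophilic aromatic iodination; the free phenol directs to its only open ortho position (the future C3'), since the para position is taken by the ester and the other ortho position by the methoxy group.

Step 2
Reactants: 3 methyl (2E)-3-(3,4,5-trimethoxyphenyl)prop-2-enoate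
Product: 4 (2E)-3-(3,4,5-trimethoxyphenyl)prop-2-en-1-ol
Conditions: i-Bu2AlH (2.5 equiv), CH2Cl2, -78 to 0 °C
Reagents that add atoms: none
Why: 1,2-Reduction of an α,β-unsaturated ester by i-Bu2AlH stops at the allylic alcohol and leaves the E alkene untouched.

Step 3
Reactants: 4 (2E)-3-(3,4,5-trimethoxyphenyl)prop-2-en-1-ol
Product: 5 methyl (2E)-3-(3,4,5-trimethoxyphenyl)prop-2-en-1-yl carbonate
Conditions: ClCO2Me, pyridine, CH2Cl2, 0 °C to rt
Reagents that add atoms: methyl chloroformate, COC(=O)Cl
Why: Acylation of a primary alcohol with a chloroformate; the methyl carbonate is the leaving group for the allylic substitution, and the methoxide it releases matches the methyl ester of the coupling partner.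

Step 4
Reactants: 2 methyl 4-hydroxy-3-iodo-5-methoxybenzoate; 5 methyl (2E)-3-(3,4,5-trimethoxyphenyl)prop-2-en-1-yl carbonate
Product: 7 methyl 3-iodo-5-methoxy-4-{[(1R)-1-(3,4,5-trimethoxyphenyl)prop-2-en-1-yl]oxy}benzoate, via lithium aryloxide 6 (not isolated)
Conditions: 2 (1.5 equiv), LiN(SiMe3)2, THF, 0 °C; then 5, [Ir(cod)Cl]2 (2 mol %), (Ra,Rc,Rc)-L (4 mol %, catalyst preactivated with n-PrNH2), THF, 50 °C
Reagents that add atoms: none
Why: Iridium-catalysed asymmetric allylic etherification: the cyclometalated monovalent iridium phosphoramidite complex ionises 5 to a trivalent iridium allyl complex, and aryloxide 6 attacks the aryl-substituted terminus from the face opposite the metal, which gives the branched ether and sets C7 (R) under ligand control. Methoxide from the carbonate can exchange the methyl ester only degenerately, and the aryl iodide is not expected to react with the iridium catalyst.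

Step 5
Reactants: 7 methyl 3-iodo-5-methoxy-4-{[(1R)-1-(3,4,5-trimethoxyphenyl)prop-2-en-1-yl]oxy}benzoate; 8 TEMPO (2,2,6,6-tetramethylpiperidin-1-oxyl)
Product: 11 methyl (2R,3S)-7-methoxy-3-{[(2,2,6,6-tetramethylpiperidin-1-yl)oxy]methyl}-2-(3,4,5-trimethoxyphenyl)-2,3-dihydro-1-benzofuran-5-carboxylate, via aryl radical 9 (not isolated), via cyclised C9 radical 10 (not isolated)
Conditions: 8 (6 equiv), Bu3SnH (5 equiv, added in portions), toluene, 70 °C
Reagents that add atoms: none
Why: Hydrogen transfer from Bu3SnH to 8 releases Bu3Sn radicals, which abstract iodine from 7 and give the sigma-aryl radical 9 at C3'. Radical 9 adds 5-exo-trig to the internal carbon of the tethered vinyl group, which forms C8-C3' and closes the dihydrofuran ring (O, C7, C8, C3', C4'); the unsubstituted terminal alkene on a three-atom tether makes this mode far faster than 6-endo attack at C9. The primary radical 10 is then captured at C9 by the persistent nitroxyl 8 at close to the diffusion limit, which forms C9-O and outruns hydrogen transfer from the stannane and neophyl-type ring expansion. The closest known reaction type is the tin hydride and TEMPO cyclisation-trapping of 2-haloaryl allyl ethers and N-allyl anilines to 3-(aminoxymethyl) dihydrobenzofurans and indolines. C7 is not touched and keeps its R configuration; C8 is set by 1,2-induction from C7, because the early chair-like transition state places the C7 aryl group pseudo-equatorial and away from the C9 methylene of the alkene, which leads to the 2,3-trans ring (8S). The step needs ring closure of 9 to beat its bimolecular quenching, which the very high cyclisation rate of 2-(allyloxy)phenyl radicals secures, and it needs oxygen capture at C9 in place of reduction, which the excess of 8 over the slowly added stannane secures. The methoxy group at C5' twists the O-C7 bond out of the plane of ring B and so holds the vinyl group over C3'.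

Step 6
Reactants: 11 methyl (2R,3S)-7-methoxy-3-{[(2,2,6,6-tetramethylpiperidin-1-yl)oxy]methyl}-2-(3,4,5-trimethoxyphenyl)-2,3-dihydro-1-benzofuran-5-carboxylate
Product: 12 methyl (2R,3S)-3-(hydroxymethyl)-7-methoxy-2-(3,4,5-trimethoxyphenyl)-2,3-dihydro-1-benzofuran-5-carboxylate
Conditions: Zn dust, AcOH/THF/H2O (3:1:1), 70 °C
Reagents that add atoms: none
Why: Reductive cleavage of the N-O bond of the alkoxyamine by zinc in acetic acid, the usual way to unmask a TEMPO-trapped primary alcohol; the ester, the aryl ethers and both stereocentres should be unaffected.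

Step 7
Reactants: 12 methyl (2R,3S)-3-(hydroxymethyl)-7-methoxy-2-(3,4,5-trimethoxyphenyl)-2,3-dihydro-1-benzofuran-5-carboxylate
Product: 13 [(2R,3S)-7-methoxy-2-(3,4,5-trimethoxyphenyl)-2,3-dihydro-1-benzofuran-3,5-diyl]dimethanol
Conditions: i-Bu2AlH (4 equiv), CH2Cl2, -78 to 0 °C
Reagents that add atoms: none
Why: Hydride reduction of the aryl methyl ester to the benzylic alcohol; the free C9 hydroxyl only consumes one equivalent of hydride as its aluminium alkoxide.

Step 8
Reactants: 13 [(2R,3S)-7-methoxy-2-(3,4,5-trimethoxyphenyl)-2,3-dihydro-1-benzofuran-3,5-diyl]dimethanol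
Product: 15 methyl (2E)-3-[(2R,3S)-3-(hydroxymethyl)-7-methoxy-2-(3,4,5-trimethoxyphenyl)-2,3-dihydro-1-benzofuran-5-yl]prop-2-enoate, via aldehyde 14 (not isolated)
Conditions: activated MnO2 (10 equiv), Ph3P=CHCO2Me (1.3 equiv), CH2Cl2, rt
Reagents that add atoms: methyl (triphenylphosphoranylidene)acetate, COC(=O)C=P(c1ccccc1)(c1ccccc1)c1ccccc1
Why: Tandem oxidation and Wittig olefination: MnO2 oxidises only the benzylic alcohol to aldehyde 14, which is trapped in the same flask by the stabilised ylide to give the E-cinnamate. The saturated C9 alcohol is not expected to be oxidised by MnO2 at room temperature.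

Step 9
Reactants: 15 methyl (2E)-3-[(2R,3S)-3-(hydroxymethyl)-7-methoxy-2-(3,4,5-trimethoxyphenyl)-2,3-dihydro-1-benzofuran-5-yl]prop-2-enoate
Product: 16 (-)-(7R,8S,7'E)-3,4,5,5'-tetramethoxy-4',7-epoxy-8,3'-neolign-7'-ene-9,9'-diol
Conditions: i-Bu2AlH (4 equiv), CH2Cl2, -78 °C
Reagents that add atoms: none
Why: 1,2-Reduction of the conjugated ester by i-Bu2AlH at low temperature gives the E allylic alcohol; neither stereocentre is involved.

## Compound list

1 | methyl 4-hydroxy-3-methoxybenzoate (methyl vanillate) | COC(=O)c1ccc(O)c(OC)c1 | starting material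
2 | methyl 4-hydroxy-3-iodo-5-methoxybenzoate | COC(=O)c1cc(I)c(O)c(OC)c1 | intermediate
3 | methyl (2E)-3-(3,4,5-trimethoxyphenyl)prop-2-enoate | COC(=O)/C=C/c1cc(OC)c(OC)c(OC)c1 | starting material
4 | (2E)-3-(3,4,5-trimethoxyphenyl)prop-2-en-1-ol | OC/C=C/c1cc(OC)c(OC)c(OC)c1 | intermediate
5 | methyl (2E)-3-(3,4,5-trimethoxyphenyl)prop-2-en-1-yl carbonate | COC(=O)OC/C=C/c1cc(OC)c(OC)c(OC)c1 | intermediate
6 | lithium 2-iodo-6-methoxy-4-(methoxycarbonyl)phenolate | [Li+].[O-]c1c(I)cc(C(=O)OC)cc1OC | intermediate
7 | methyl 3-iodo-5-methoxy-4-{[(1R)-1-(3,4,5-trimethoxyphenyl)prop-2-en-1-yl]oxy}benzoate | COc1cc([C@@H](C=C)Oc2c(I)cc(C(=O)OC)cc2OC)cc(OC)c1OC | intermediate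
8 | 2,2,6,6-tetramethylpiperidin-1-oxyl (TEMPO) | CC1(C)CCCC(C)(C)N1[O] | starting material
9 | 3-methoxy-5-(methoxycarbonyl)-2-{[(1R)-1-(3,4,5-trimethoxyphenyl)prop-2-en-1-yl]oxy}phenyl radical | COc1cc([C@@H](C=C)Oc2[c]cc(C(=O)OC)cc2OC)cc(OC)c1OC | intermediate
10 | [(2R,3R)-7-methoxy-5-(methoxycarbonyl)-2-(3,4,5-trimethoxyphenyl)-2,3-dihydro-1-benzofuran-3-yl]methyl radical (2,3-trans) | COc1cc([C@@H]2Oc3c(OC)cc(C(=O)OC)cc3[C@H]2[CH2])cc(OC)c1OC | intermediate
11 | methyl (2R,3S)-7-methoxy-3-{[(2,2,6,6-tetramethylpiperidin-1-yl)oxy]methyl}-2-(3,4,5-trimethoxyphenyl)-2,3-dihydro-1-benzofuran-5-carboxylate | COc1cc([C@@H]2Oc3c(OC)cc(C(=O)OC)cc3[C@H]2CON4C(C)(C)CCCC4(C)C)cc(OC)c1OC | intermediate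
12 | methyl (2R,3S)-3-(hydroxymethyl)-7-methoxy-2-(3,4,5-trimethoxyphenyl)-2,3-dihydro-1-benzofuran-5-carboxylate | COc1cc([C@@H]2Oc3c(OC)cc(C(=O)OC)cc3[C@H]2CO)cc(OC)c1OC | intermediate
13 | [(2R,3S)-7-methoxy-2-(3,4,5-trimethoxyphenyl)-2,3-dihydro-1-benzofuran-3,5-diyl]dimethanol | COc1cc([C@@H]2Oc3c(OC)cc(CO)cc3[C@H]2CO)cc(OC)c1OC | intermediate
14 | (2R,3S)-3-(hydroxymethyl)-7-methoxy-2-(3,4,5-trimethoxyphenyl)-2,3-dihydro-1-benzofuran-5-carbaldehyde | COc1cc([C@@H]2Oc3c(OC)cc(C=O)cc3[C@H]2CO)cc(OC)c1OC | intermediate
15 | methyl (2E)-3-[(2R,3S)-3-(hydroxymethyl)-7-methoxy-2-(3,4,5-trimethoxyphenyl)-2,3-dihydro-1-benzofuran-5-yl]prop-2-enoate | COc1cc([C@@H]2Oc3c(OC)cc(/C=C/C(=O)OC)cc3[C@H]2CO)cc(OC)c1OC | intermediate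
16 | (-)-(7R,8S,7'E)-3,4,5,5'-tetramethoxy-4',7-epoxy-8,3'-neolign-7'-ene-9,9'-diol | COc1cc([C@@H]2Oc3c(OC)cc(/C=C/CO)cc3[C@H]2CO)cc(OC)c1OC | target

## Step count and risk

Total step count: 9 (steps 1 to 9).
Longest linear sequence: 8 steps (from 3 through steps 2, 3, 4, 5, 6, 7, 8 and 9 to 16). The branch from 1 joins at step 4.

Least certain steps:

**Step 5 (key step).** The most likely failure is incomplete 1,2-induction at C8: the aryl radical closes through a very early transition state, so the preference for the pseudo-equatorial C7 aryl group may be modest and the cis ring may form alongside the trans one. Premature quenching of the aryl radical is a lesser concern if stannane and nitroxyl are badly balanced.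
- Fallback: C8 is set by thermodynamic equilibration of an enolisable centre in place of kinetic induction. It sets out from 12, carried as the mixture of C8 epimers, and returns at 13.
- The C9 alcohol would be oxidised directly (PhI(OAc)2, TEMPO cat., MeCN/H2O, rt) to the C3-epimeric (2R)-7-methoxy-5-(methoxycarbonyl)-2-(3,4,5-trimethoxyphenyl)-2,3-dihydro-1-benzofuran-3-carboxylic acid F1.
- F1 would be esterified (Me3SiCHN2, MeOH/toluene) and the crude diester equilibrated with NaOMe in MeOH to dimethyl (2R,3R)-7-methoxy-2-(3,4,5-trimethoxyphenyl)-2,3-dihydro-1-benzofuran-3,5-dicarboxylate F2, the trans isomer. Ring opening at C7 from the ester enolate would be a stereoelectronically disfavoured reverse 5-endo process, so C7 should hold.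
- LiAlH4 in THF at 0 °C would then reduce both esters to give 13.

**Step 4.** The aryloxide is hindered on both ortho sides and made less nucleophilic by the para ester, so attack on the allyl iridium intermediate may be slow. The product ether, with a good aryloxide leaving group on a benzylic allylic carbon, may ionise again on the catalyst and lose branched selectivity and enantiomeric purity.
- Fallback: Mitsunobu etherification with a preformed chiral alcohol. It sets out from 2 and returns at 7.
- 3,4,5-Trimethoxybenzaldehyde F3 and CH2=CHMgBr (THF, 0 °C) would give racemic 1-(3,4,5-trimethoxyphenyl)prop-2-en-1-ol F4.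
- Lipase resolution (CAL-B, vinyl acetate), which acylates the R enantiomer of such secondary alcohols, would leave (1S)-1-(3,4,5-trimethoxyphenyl)prop-2-en-1-ol F5 beside (1R)-1-(3,4,5-trimethoxyphenyl)prop-2-en-1-yl acetate F6.
- Coupling of F5 with 2 (PPh3, diisopropyl azodicarboxylate, toluene, 0 °C) should proceed with inversion to give 7.

**Step 6.** Hot acetic acid may promote ionisation of the benzylic C7-O bond, with erosion of configuration at C7, or electron transfer to the hindered alkoxyamine may be sluggish.
- Fallback: oxidative in place of reductive N-O cleavage. It sets out from 11 and returns at 12.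
- mCPBA in CH2Cl2 at 0 °C would oxidise the nitrogen, and the N-oxide would fragment to methyl (2R,3R)-3-formyl-7-methoxy-2-(3,4,5-trimethoxyphenyl)-2,3-dihydro-1-benzofuran-5-carboxylate F7.
- F7 would be reduced at once with NaBH4 in MeOH at 0 °C to give 12.

**Step 8.** Prolonged contact with a large excess of MnO2 may erode chemoselectivity, through slow oxidation of the C9 carbinol or dehydrogenation of the dihydrofuran ring, or the oxidation may stall while the ylide degrades.
- Fallback: the alkoxyamine is kept as the protecting group for the C9 oxygen, so no chemoselective oxidation is needed. It sets out from 11 and returns at 15.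
- i-Bu2AlH (CH2Cl2, -78 to 0 °C) would give [(2R,3S)-7-methoxy-3-{[(2,2,6,6-tetramethylpiperidin-1-yl)oxy]methyl}-2-(3,4,5-trimethoxyphenyl)-2,3-dihydro-1-benzofuran-5-yl]methanol F8.
- Dess-Martin periodinane (CH2Cl2, rt) would give (2R,3S)-7-methoxy-3-{[(2,2,6,6-tetramethylpiperidin-1-yl)oxy]methyl}-2-(3,4,5-trimethoxyphenyl)-2,3-dihydro-1-benzofuran-5-carbaldehyde F9.
- Ph3P=CHCO2Me (CH2Cl2, rt) would give methyl (2E)-3-[(2R,3S)-7-methoxy-3-{[(2,2,6,6-tetramethylpiperidin-1-yl)oxy]methyl}-2-(3,4,5-trimethoxyphenyl)-2,3-dihydro-1-benzofuran-5-yl]prop-2-enoate F10.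
- Zn dust in AcOH/THF/H2O would then release the C9 alcohol to give 15.

## Further compounds

F1 | step 5 | (2R)-7-methoxy-5-(methoxycarbonyl)-2-(3,4,5-trimethoxyphenyl)-2,3-dihydro-1-benzofuran-3-carboxylic acid (mixture of C3 epimers) | COc1cc([C@@H]2Oc3c(OC)cc(C(=O)OC)cc3C2C(=O)O)cc(OC)c1OC
F2 | step 5 | dimethyl (2R,3R)-7-methoxy-2-(3,4,5-trimethoxyphenyl)-2,3-dihydro-1-benzofuran-3,5-dicarboxylate | COc1cc([C@@H]2Oc3c(OC)cc(C(=O)OC)cc3[C@H]2C(=O)OC)cc(OC)c1OC
F3 | step 4 | 3,4,5-trimethoxybenzaldehyde | COc1cc(C=O)cc(OC)c1OC
F4 | step 4 | rac-1-(3,4,5-trimethoxyphenyl)prop-2-en-1-ol | COc1cc(C(O)C=C)cc(OC)c1OC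
F5 | step 4 | (1S)-1-(3,4,5-trimethoxyphenyl)prop-2-en-1-ol | COc1cc([C@H](C=C)O)cc(OC)c1OC
F6 | step 4 | (1R)-1-(3,4,5-trimethoxyphenyl)prop-2-en-1-yl acetate | COc1cc([C@@H](C=C)OC(C)=O)cc(OC)c1OC
F7 | step 6 | methyl (2R,3R)-3-formyl-7-methoxy-2-(3,4,5-trimethoxyphenyl)-2,3-dihydro-1-benzofuran-5-carboxylate | COc1cc([C@@H]2Oc3c(OC)cc(C(=O)OC)cc3[C@H]2C=O)cc(OC)c1OC
F8 | step 8 | [(2R,3S)-7-methoxy-3-{[(2,2,6,6-tetramethylpiperidin-1-yl)oxy]methyl}-2-(3,4,5-trimethoxyphenyl)-2,3-dihydro-1-benzofuran-5-yl]methanol | COc1cc([C@@H]2Oc3c(OC)cc(CO)cc3[C@H]2CON4C(C)(C)CCCC4(C)C)cc(OC)c1OC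
F9 | step 8 | (2R,3S)-7-methoxy-3-{[(2,2,6,6-tetramethylpiperidin-1-yl)oxy]methyl}-2-(3,4,5-trimethoxyphenyl)-2,3-dihydro-1-benzofuran-5-carbaldehyde | COc1cc([C@@H]2Oc3c(OC)cc(C=O)cc3[C@H]2CON4C(C)(C)CCCC4(C)C)cc(OC)c1OC
F10 | step 8 | methyl (2E)-3-[(2R,3S)-7-methoxy-3-{[(2,2,6,6-tetramethylpiperidin-1-yl)oxy]methyl}-2-(3,4,5-trimethoxyphenyl)-2,3-dihydro-1-benzofuran-5-yl]prop-2-enoate | COc1cc([C@@H]2Oc3c(OC)cc(/C=C/C(=O)OC)cc3[C@H]2CON4C(C)(C)CCCC4(C)C)cc(OC)c1OC
A1 | alternative 1 | methyl 3-[1-(tert-butyldimethylsilyloxy)-3-(4,4,5,5-tetramethyl-1,3,2-dioxaborolan-2-yl)-3-(3,4,5-trimethoxyphenyl)propan-2-yl]-4-fluoro-5-methoxybenzoate (anti adduct) | COc1cc([C@H](B2OC(C)(C)C(C)(C)O2)[C@H](CO[Si](C)(C)C(C)(C)C)c2cc(C(=O)OC)cc(OC)c2F)cc(OC)c1OC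
A2 | alternative 1 | tert-butyldimethyl{[(2E)-3-(4,4,5,5-tetramethyl-1,3,2-dioxaborolan-2-yl)prop-2-en-1-yl]oxy}silane | CC(C)(C)[Si](C)(C)OC/C=C/B1OC(C)(C)C(C)(C)O1
A3 | alternative 1 | (3,4,5-trimethoxyphenyl)lithium | [Li]c1cc(OC)c(OC)c(OC)c1
A4 | alternative 1 | lithium [(1E)-3-(tert-butyldimethylsilyloxy)prop-1-en-1-yl](pinacolato)(3,4,5-trimethoxyphenyl)borate | [Li+].COc1cc([B-]2(/C=C/CO[Si](C)(C)C(C)(C)C)OC(C)(C)C(C)(C)O2)cc(OC)c1OC
A5 | alternative 1 | methyl 4-fluoro-3-methoxy-5-{[(trifluoromethyl)sulfonyl]oxy}benzoate | COC(=O)c1cc(OC)c(F)c(OS(=O)(=O)C(F)(F)F)c1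
A6 | alternative 2 | (2R,3S)-5-bromo-7-methoxy-2-(3,4,5-trimethoxyphenyl)-3-(triisopropylsilyloxymethyl)-2,3-dihydro-1-benzofuran | COc1cc([C@@H]2Oc3c(OC)cc(Br)cc3[C@H]2CO[Si](C(C)C)(C(C)C)C(C)C)cc(OC)c1OC
A7 | alternative 2 | 4-bromo-2-methoxy-6-[1-(4-methylphenylsulfonyl)-2-(triisopropylsilyloxy)ethyl]phenol (racemic) | COc1cc(Br)cc(C(CO[Si](C(C)C)(C(C)C)C(C)C)S(=O)(=O)c2ccc(C)cc2)c1O
A8 | alternative 2 | (2R,5R)-2,5-dimethyl-1-(3,4,5-trimethoxybenzyl)thiolan-1-ium trifluoromethanesulfonate | C[C@@H]1CC[C@@H](C)[S+]1Cc1cc(OC)c(OC)c(OC)c1.[O-]S(=O)(=O)C(F)(F)F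
A9 | alternative 2 | 4-bromo-2-methoxy-6-[2-(triisopropylsilyloxy)ethylidene]cyclohexa-2,4-dien-1-one (alkene geometry not defined) | O=C1C(OC)=CC(Br)=CC1=CCO[Si](C(C)C)(C(C)C)C(C)C
A10 | alternative 2 | (2R,5R)-2,5-dimethylthiolan-1-ium-1-yl (3,4,5-trimethoxyphenyl)methanide | C[C@@H]1CC[C@@H](C)[S+]1[CH-]c1cc(OC)c(OC)c(OC)c1
A11 | alternative 3 | methyl (2R,3R)-5-bromo-7-methoxy-2-(3,4,5-trimethoxyphenyl)-2,3-dihydro-1-benzofuran-3-carboxylate (trans) | COc1cc([C@@H]2Oc3c(OC)cc(Br)cc3[C@H]2C(=O)OC)cc(OC)c1OC
A12 | alternative 3 | (2R)-6-bromo-8-methoxy-2-(3,4,5-trimethoxyphenyl)-2,3-dihydro-4H-chromen-4-one | COc1cc([C@H]2CC(=O)c3cc(Br)cc(OC)c3O2)cc(OC)c1OC
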